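## Retrosynthetic overview
1. The prenyl group comes from a C5-allyl group by cross metathesis. The C5-allyl comes from the 4-O-allyl ether by aromatic Claisen rearrangement, because C5 is the only free ortho position.
2. The 2-aryl-3-formylbenzofuran comes from acid-induced opening and re-closure of a 3-aroyl-2-methoxy-2,3-dihydrobenzofuran, which comes from a beta-keto dimethyl acetal.
3. The beta-keto acetal comes from a chalcone by a 1,2-aryl shift induced by trivalent iodine.
4. The chalcone comes from an intermolecular Claisen–Schmidt aldol condensation (key C–C bond) of 2,4-bis(benzyloxy)acetophenone with the symmetric 4-methoxy-2,6-bis(methoxymethoxy)benzaldehyde.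
5. Both benzene rings are bought. The furan is the only ring formed, first as a dihydrofuran acetal and then re-closed on the ketone.

Assumption: the target has no stereocentre and no stereogenic double bond, so it is achiral and needs no enantiocontrol. The stereocentres in 6, 8, 9, 10 and 13 are racemic and transient.

## Route

Step 1
Reactants: 1 2,4-dihydroxyacetophenone
Product: 2 2,4-bis(benzyloxy)acetophenone
Conditions: BnBr (2.5 equiv), K2CO3 (3 equiv), DMF, 80 °C
Reagents that add atoms: benzyl bromide, BrCc1ccccc1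
Why: Williamson ether synthesis; hot DMF also alkylates the chelated 2-OH, and benzyl ethers survive the base, the oxidant and the acids used in steps 4–9.

Step 2
Reactants: 3 2,4,6-trimethoxybenzaldehyde
Product: 4 2,6-dihydroxy-4-methoxybenzaldehyde
Conditions: AlCl3 (4 equiv), CH2Cl2, 0 °C → reflux; then ice-water
Reagents that add atoms: none
Why: Carbonyl-directed Lewis acid demethylation cleaves only the two methoxy groups ortho to the formyl group and leaves the para methoxy group intact.

Step 3
Reactants: 4 2,6-dihydroxy-4-methoxybenzaldehyde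
Product: 5 4-methoxy-2,6-bis(methoxymethoxy)benzaldehyde
Conditions: NaH (2.5 equiv), MOMCl (2.5 equiv), DMF, 0 °C → rt
Reagents that add atoms: chloromethyl methyl ether, COCCl
Why: O-alkylation of the bis-phenoxide (acetal protection) gives a base-stable, acid-labile mask, and the symmetric substitution removes any later regiochemical question.

Step 4
Reactants: 2 2,4-bis(benzyloxy)acetophenone; 5 4-methoxy-2,6-bis(methoxymethoxy)benzaldehyde
Product: 7 (E)-1-[2,4-bis(benzyloxy)phenyl]-3-[4-methoxy-2,6-bis(methoxymethoxy)phenyl]prop-2-en-1-one, via aldol adduct 6 (not isolated)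
Conditions: KOH (5 equiv), EtOH–THF, rt → 50 °C
Reagents that add atoms: none
Why: Claisen–Schmidt aldol condensation of a methyl ketone enolate with a non-enolisable aldehyde, followed by E1cB dehydration, gives the thermodynamic E-enone; the MOM and benzyl ethers are inert to hydroxide.

Step 5
Reactants: 7 (E)-chalcone
Product: 8 1-[2,4-bis(benzyloxy)phenyl]-3,3-dimethoxy-2-[4-methoxy-2,6-bis(methoxymethoxy)phenyl]propan-1-one (racemic)
Conditions: PhI(OH)OTs (1.2 equiv), MeOH, 0 °C → rt
Reagents that add atoms: methanol, CO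
Why: Oxidative chalcone rearrangement, in which trivalent iodine and methanol add across the electron-rich styrenyl C=C and loss of PhI drives a 1,2-shift of the trialkoxyaryl ring through a phenonium ion; the new stereocentre is racemic and is erased in step 7.

Step 6
Reactants: 8 beta-keto dimethyl acetal
Product: 9 [2,4-bis(benzyloxy)phenyl](4-hydroxy-2,6-dimethoxy-2,3-dihydro-1-benzofuran-3-yl)methanone (racemic cis/trans mixture)
Conditions: p-TsOH·H2O (0.2 equiv), MeOH–THF, rt
Reagents that add atoms: none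
Why: Acid-catalysed methanolysis of both MOM groups frees two equivalent phenols, and one of them closes on the neighbouring acetal (transacetalisation to a five-membered ring); both stereocentres are uncontrolled and are erased in step 7.

Step 7
Reactants: 9 3-aroyl-2-methoxy-2,3-dihydrobenzofuran
Product: 11 2-[2,4-bis(benzyloxy)phenyl]-4-hydroxy-6-methoxy-1-benzofuran-3-carbaldehyde, via keto aldehyde 10 (not isolated)
Conditions: p-TsOH·H2O (1 equiv), (CF3)2CHOH, rt
Reagents that add atoms: water (from p-TsOH·H2O), O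
Why: In the strongly ionising, weakly nucleophilic solvent the cyclic acetal opens, a phenol re-closes on the aryl ketone, and irreversible cyclodehydration gives the aromatic furan; the benzyl ether on the 2'-oxygen blocks isoflavone formation.

Step 8
Reactants: 11 4-hydroxybenzofuran-3-carbaldehyde
Product: 12 2-[2,4-bis(benzyloxy)phenyl]-6-methoxy-4-(prop-2-en-1-yloxy)-1-benzofuran-3-carbaldehyde
Conditions: allyl bromide (1.5 equiv), K2CO3 (2 equiv), DMF, 50 °C
Reagents that add atoms: allyl bromide, C=CCBr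
Why: Williamson ether synthesis on the only free hydroxyl group in the molecule.

Step 9
Reactants: 12 4-O-allyl ether
Product: 14 2-[2,4-bis(benzyloxy)phenyl]-4-hydroxy-6-methoxy-5-(prop-2-en-1-yl)-1-benzofuran-3-carbaldehyde, via cyclohexadienone 13 (not isolated)
Conditions: PhNEt2, 200 °C, sealed tube, Ar
Reagents that add atoms: none
Why: Aromatic Claisen [3,3]-rearrangement delivers the allyl group to C5, because the other ortho position is the ring-fusion carbon C3a, and tautomerisation restores the phenol.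

Step 10
Reactants: 14 5-allyl bis(benzyl ether)
Product: 15 2-(2,4-dihydroxyphenyl)-4-hydroxy-6-methoxy-5-(prop-2-en-1-yl)-1-benzofuran-3-carbaldehyde
Conditions: BCl3 (5 equiv), C6HMe5 (6 equiv), CH2Cl2, −78 °C; then MeOH
Reagents that add atoms: none
Why: Lewis acid debenzylation with pentamethylbenzene as a non-basic benzyl cation scavenger (Friedel–Crafts trapping) is non-reductive, so at −78 °C the terminal alkene, the aldehyde and the unchelated 6-methoxy group survive.

Step 11
Reactants: 15 5-allyl triol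
Product: 16 2-(2,4-dihydroxyphenyl)-4-hydroxy-6-methoxy-5-(3-methylbut-2-en-1-yl)-1-benzofuran-3-carbaldehyde (target)
Conditions: 2-methylbut-2-ene (excess), second-generation Grubbs catalyst RuCl2(=CHPh)(PCy3)(H2IMes) (5 mol%), 1,4-benzoquinone (10 mol%), CH2Cl2, 40 °C, sealed tube
Reagents that add atoms: 2-methylbut-2-ene, CC=C(C)C
Why: Olefin cross metathesis of a terminal alkene with excess trisubstituted alkene exchanges =CH2 for =CMe2; the catalyst tolerates free phenols and aldehydes, and benzoquinone suppresses allyl-to-propenyl isomerisation.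

## Compound list
1 | 2,4-dihydroxyacetophenone | CC(=O)c1ccc(O)cc1O | starting material
2 | 2,4-bis(benzyloxy)acetophenone | CC(=O)c1ccc(OCc2ccccc2)cc1OCc1ccccc1 | intermediate
3 | 2,4,6-trimethoxybenzaldehyde | COc1cc(OC)c(C=O)c(OC)c1 | starting material
4 | 2,6-dihydroxy-4-methoxybenzaldehyde | COc1cc(O)c(C=O)c(O)c1 | intermediate
5 | 4-methoxy-2,6-bis(methoxymethoxy)benzaldehyde | COCOc1cc(OC)cc(OCOC)c1C=O | intermediate
6 | aldol adduct, 1-[2,4-bis(benzyloxy)phenyl]-3-hydroxy-3-[4-methoxy-2,6-bis(methoxymethoxy)phenyl]propan-1-one (racemic, not isolated) | O=C(CC(O)c1c(OCOC)cc(OC)cc1OCOC)c1ccc(OCc2ccccc2)cc1OCc1ccccc1 | intermediate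
7 | (E)-1-[2,4-bis(benzyloxy)phenyl]-3-[4-methoxy-2,6-bis(methoxymethoxy)phenyl]prop-2-en-1-one | O=C(/C=C/c1c(OCOC)cc(OC)cc1OCOC)c1ccc(OCc2ccccc2)cc1OCc1ccccc1 | intermediate
8 | 1-[2,4-bis(benzyloxy)phenyl]-3,3-dimethoxy-2-[4-methoxy-2,6-bis(methoxymethoxy)phenyl]propan-1-one (racemic) | COC(OC)C(C(=O)c1ccc(OCc2ccccc2)cc1OCc1ccccc1)c1c(OCOC)cc(OC)cc1OCOC | intermediate
9 | [2,4-bis(benzyloxy)phenyl](4-hydroxy-2,6-dimethoxy-2,3-dihydro-1-benzofuran-3-yl)methanone (racemic cis/trans mixture) | COC1Oc2cc(OC)cc(O)c2C1C(=O)c1ccc(OCc2ccccc2)cc1OCc1ccccc1 | intermediate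
10 | keto aldehyde, 3-[2,4-bis(benzyloxy)phenyl]-2-(2,6-dihydroxy-4-methoxyphenyl)-3-oxopropanal (racemic, not isolated) | O=CC(C(=O)c1ccc(OCc2ccccc2)cc1OCc1ccccc1)c1c(O)cc(OC)cc1O | intermediate
11 | 2-[2,4-bis(benzyloxy)phenyl]-4-hydroxy-6-methoxy-1-benzofuran-3-carbaldehyde | COc1cc(O)c2c(C=O)c(-c3ccc(OCc4ccccc4)cc3OCc3ccccc3)oc2c1 | intermediate
12 | 2-[2,4-bis(benzyloxy)phenyl]-6-methoxy-4-(prop-2-en-1-yloxy)-1-benzofuran-3-carbaldehyde | C=CCOc1cc(OC)cc2oc(-c3ccc(OCc4ccccc4)cc3OCc3ccccc3)c(C=O)c12 | intermediate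
13 | cyclohexadienone, 2-[2,4-bis(benzyloxy)phenyl]-6-methoxy-4-oxo-5-(prop-2-en-1-yl)-4,5-dihydro-1-benzofuran-3-carbaldehyde (racemic, not isolated) | C=CCC1C(=O)c2c(C=O)c(-c3ccc(OCc4ccccc4)cc3OCc3ccccc3)oc2C=C1OC | intermediate
14 | 2-[2,4-bis(benzyloxy)phenyl]-4-hydroxy-6-methoxy-5-(prop-2-en-1-yl)-1-benzofuran-3-carbaldehyde | C=CCc1c(OC)cc2oc(-c3ccc(OCc4ccccc4)cc3OCc3ccccc3)c(C=O)c2c1O | intermediate
15 | 2-(2,4-dihydroxyphenyl)-4-hydroxy-6-methoxy-5-(prop-2-en-1-yl)-1-benzofuran-3-carbaldehyde | C=CCc1c(OC)cc2oc(-c3ccc(O)cc3O)c(C=O)c2c1O | intermediate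
16 | 2-(2,4-dihydroxyphenyl)-4-hydroxy-6-methoxy-5-(3-methylbut-2-en-1-yl)-1-benzofuran-3-carbaldehyde (achiral) | COc1cc2oc(-c3ccc(O)cc3O)c(C=O)c2c(O)c1CC=C(C)C | target

## Step count and risks
Total steps: 11. Longest linear sequence: 10 steps (3 → 16, steps 2–11).

**Risk 1, step 5 (oxidative rearrangement).** The very electron-rich ring A could be attacked by the oxidant in place of the alkene. The fallback sets out from 7 and comes back at 9.
- Chalcone 7 is epoxidised under Weitz–Scheffer conditions (30% H2O2, NaOH, MeOH–THF, 0 °C → rt) to the racemic trans-epoxy ketone F1.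
- BF3·OEt2 (0.2 equiv, CH2Cl2, −78 °C) ionises the benzylic C–O bond, and a 1,2-acyl shift gives the MOM-protected keto aldehyde F2. This compound has the carbon skeleton of 8 and was made without exposing the arenes to an electrophilic oxidant.
- p-TsOH·H2O in MeOH at rt then removes the MOM groups and closes the cyclic methyl acetal 9.

**Risk 2, step 7 (re-closure).** Loss of methanol from 9 could give the isomeric 3-aroylbenzofuran. The fallback sets out from 9 and comes back at 11.
- Ethane-1,2-dithiol (1.1 equiv) with catalytic p-TsOH in CH2Cl2 at rt opens the cyclic acetal to the dithiolane ketone F3. The aldehyde carbon is now locked, so the aryl ketone is the only electrophile left for the phenols.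
- p-TsOH in refluxing toluene (Dean–Stark) then gives the 3-(1,3-dithiolan-2-yl)benzofuran F4.
- MeI and CaCO3 in MeCN–H2O at 40 °C unmask aldehyde 11.

**Risk 3, step 10 (debenzylation next to an alkene, a chelating aldehyde and an aryl methyl ether).** The fallback sets out from 14 and comes back at 16, and it reverses the order of events.
- Cross metathesis of 14 under the conditions of step 11 gives the prenylated bis(benzyl ether) F5.
- The trisubstituted alkene of F5 is hydrogenated far more slowly than a terminal one. Catalytic transfer hydrogenolysis (Pd/C, 1,4-cyclohexadiene, EtOH, rt, closely monitored) therefore removes both benzyl ethers and gives 16 directly.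

## Further compounds
F1 | step 5 | trans-[2,4-bis(benzyloxy)phenyl]{3-[4-methoxy-2,6-bis(methoxymethoxy)phenyl]oxiran-2-yl}methanone (racemic, one enantiomer drawn) | O=C([C@@H]1O[C@H]1c2c(OCOC)cc(OC)cc2OCOC)c3ccc(OCc4ccccc4)cc3OCc5ccccc5
F2 | step 5 | 3-[2,4-bis(benzyloxy)phenyl]-2-[4-methoxy-2,6-bis(methoxymethoxy)phenyl]-3-oxopropanal (racemic) | O=CC(C(=O)c1ccc(OCc2ccccc2)cc1OCc1ccccc1)c1c(OCOC)cc(OC)cc1OCOC
F3 | step 7 | 1-[2,4-bis(benzyloxy)phenyl]-2-(2,6-dihydroxy-4-methoxyphenyl)-2-(1,3-dithiolan-2-yl)ethan-1-one (racemic) | O=C(C(C1SCCS1)c1c(O)cc(OC)cc1O)c1ccc(OCc2ccccc2)cc1OCc1ccccc1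
F4 | step 7 | 2-[2,4-bis(benzyloxy)phenyl]-3-(1,3-dithiolan-2-yl)-6-methoxy-1-benzofuran-4-ol | COc1cc(O)c2c(C3SCCS3)c(-c3ccc(OCc4ccccc4)cc3OCc3ccccc3)oc2c1
F5 | step 10 | 2-[2,4-bis(benzyloxy)phenyl]-4-hydroxy-6-methoxy-5-(3-methylbut-2-en-1-yl)-1-benzofuran-3-carbaldehyde | COc1cc2oc(-c3ccc(OCc4ccccc4)cc3OCc3ccccc3)c(C=O)c2c(O)c1CC=C(C)C
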